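(The runs were generated by integration with constants of no real substance; scatter was added.)

Two questions stand on this flask, and I reckon them from a time constant, which gives the starting material left, together with a share read from the runs, which splits the converted material between target and isomer.

| flask | starting material | precatalyst | remark | time |
|---|---|---|---|---|
| south-west | 0.050 M | 0.93 mol% | run made earlier |  |
| north-west | 0.075 M | 0.93 mol% | run made earlier |  |
| flask | 0.10 M | 0.93 mol% |  | 50 min |

| run | time / min | target / % | starting material / % | catalyst intermediate / % | isomer of the product / % |
|---|---|---|---|---|---|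
| south-west | 10.0 | 12.6 | 82.7 | 2.9 | 4.2 |
| south-west | 20.0 | 26.6 | 63.4 | 0 | 6.9 |
| south-west | 30.0 | 36.0 | 51.6 | 1.4 | 11.4 |
| south-west | 40.0 | 44.7 | 40.6 | 0.6 | 15.4 |
| south-west | 50.0 | 51.4 | 29.6 | 0 | 19.1 |
| south-west | 60.0 | 56.6 | 24.2 | 0.7 | 20.7 |
| north-west | 4.00 | 6.3 | 91.7 | 0 | 1.0 |
| north-west | 12.0 | 23.9 | 68.3 | 0 | 6.2 |
| north-west | 20.0 | 36.1 | 52.6 | 1.8 | 10.8 |
| north-west | 30.0 | 46.7 | 39.1 | 0 | 14.6 |
| north-west | 50.0 | 62.7 | 16.3 | 0.9 | 19.4 |
| north-west | 60.0 | 63.6 | 12.0 | 0 | 23.0 |

(scatter of a reading: 1 percentage point)

- where most of what was charged as starting material, at 50 min is found (catalyst intermediate / isomer of the product / starting material / target)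
- the largest share itself, whichever of these holds it, in percent of the starting material charged

- the earlier runs were read with a standard deviation of 1 percentage point

In the north-west run the starting material falls to 16.3% in 50.0 min, which is a first-order time constant of 27.6 min; the south-west run gives 41.1 min. The loading is the same in both, so the catalyst concentration goes with the charge, and the ratio of these times, 1.49, matches the ratio of the charges, 1.50. Scaled to this flask, that gives the consumption time, the pseudo-first-order time in which starting material falls by the factor e at the charged catalyst concentration: 20.7 min.

After 50 min I therefore expect 8.90% of the starting material to remain. In the north-west run at 50.0 min, target holds 76.4% of the converted material, which would put target at 69.6%. That share is the weak link, since it rests on one pair of readings. The last readings of both runs together give 73.3%, so I commit to target at 66.8%, with the isomer at 24.3%.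

The forecast reads “time × concentration is the natural clock” and names target at 65.5%, a little below my figure.

The flask gives target at 66.4%.

    starting material + free catalyst → catalyst intermediate (k = 8.10 /M/s)
    target ⇌ isomer of the product (K = 0.360, k = 0.00180 /s)
    precatalyst ⇌ free catalyst (K = 0.120, k = 0.00200 /s)
    catalyst intermediate → free catalyst + target (k = 0.890 /s)

In this flask, catalyst intermediate passes on to target with a half-life of 0.78 s at 14.5 min, while precatalyst holds 82.7% of the catalyst at 5.00 min and 88.4% at 50.0 min. Alongside, target and isomer exchange with a relaxation half-life of 1.70 min, and half of that turnover is done by 16.9 min. The consumption time of 20.7 min gave 8.90% against the 10.2% of starting material found here. Shortened by the factor 3.98 for the neighbour flask with 3.7 mol% of precatalyst, it gives 0.00662% left at 50 min; that flask holds 0.0086%, with target at 73.5%.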